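## The problem

The target 21 is a linear tetramer of four benzene rings joined by three diaryl ether oxygens and carrying ten free hydroxyl groups; it has no stereocentre, so every selectivity question is one of regiochemistry. The rings are lettered A (2,4,6-trihydroxyphenyl end), B, C and D (3,4,5-trihydroxyphenyl end), and in rings B, C and D C1 is the carbon bound to the oxygen shared with the preceding ring and C4 is para to it. Each ether oxygen sits on one side on a carbon flanked by two oxygenated ortho carbons (the ether carbon of ring A, C4 of ring B, C4 of ring C), so any phenol used as the nucleophile is doubly ortho-substituted. All four rings are electron-rich, which excludes SNAr and makes metal-catalysed C–O coupling slow in both partners. The ten oxygens must travel protected and be released at the very end, because the free polyphenol, with a pyrogallol-type ring D and a phloroglucinol-type ring A, is easily oxidised by air, above all as its phenoxide. Rings B, C and D differ only in what C4–O carries, which invites one building block used three times. The enabling feature lies on the other side of each ether oxygen: C1 of rings B, C and D has C2–H as neighbour and an oxygen on C3, exactly the pattern left when a nucleophile adds to a 3-alkoxybenzyne whose triple bond lies between C1 and C2.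

## Retrosynthesis

**Protecting groups.** Target 21 is traced to the nonamethyl ether 20, whose only free hydroxyl is the flanked one on ring D. Methyl ethers are chosen as permanent groups because they survive fluoride, organolithium, triflic anhydride and hydrogenolysis, and are small enough not to add to the crowding at the nucleophilic oxygen. One operation with BBr3 must then cleave nine O–CH3 bonds without touching the three aryl–O–aryl bonds.

**Ring D.** Phenol 20 comes from benzyl ether 19 by hydrogenolysis. The benzyl group is removed before the Lewis acid step so that no benzyl cation is formed next to four very nucleophilic rings. The O–C1 bond of ring D in 19 is cut to give trimer phenol 18 and silylaryl triflate 13. Cutting on the C1 side, not the flanked side, puts the crowded carbon in the nucleophile, where it needs only a lone pair, and the uncrowded carbon in the electrophile.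

**Rings C and B.** The same cut, repeated, takes 18 through benzyl ether 17 to dimer phenol 16 and 13, and 16 through benzyl ether 15 to 2,4,6-trimethoxyphenol 3 and 13. Each cycle removes one ring and returns a phenol of the same type, so one reaction and one reagent serve three times. The C4 benzyl ether of 13 becomes the next flanked hydroxyl after each hydrogenolysis.

**Key disconnection.** Dimer 15 is cut at the O–C1 bond of ring B into phenol 3 and benzyne 14, released from 13. The forward reaction must add the phenoxide to C1 and not C2 of 14. The methoxy group on C3, next to the triple bond, is relied on for this.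

**Aryne precursor.** Triflate 13 needs silicon on the carbon between the triflate and a methoxy group. It is traced to silyl ether 10 by bromine–lithium exchange, retro-Brook migration and triflation. Silyl ether 10 comes from bromophenol 9, which comes from the C2-symmetric phenol 8 by bromination at the only kind of free position. Phenol 8 comes from aldehyde 6 by Dakin oxidation, and 6 from syringaldehyde 4 and benzyl bromide 5. Syringaldehyde already holds the 3,5-dimethoxy-4-hydroxy pattern, so nothing on the ring has to be differentiated.

**Ring A.** Phenol 3 is traced to 2,4,6-trimethoxybenzaldehyde 1 by Dakin oxidation, which turns the formyl carbon's position into the flanked hydroxyl.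

## Roads not taken

**Alternative 1:** The cut goes through ring B itself, at its C2–C3 and C5–C6 bonds. Enol ether A1 (dimethyl 3-(2,4,6-trimethoxyphenoxy)pent-2-enedioate, derived from phenol 3) would be acylated at both carbons flanking its enol ether carbon by aryloxymalonyl dichloride A2. Aromatisation would give the 4,6-dihydroxyisophthalate A3.

- Merits: neither oxygen of ring B is ever joined to an aromatic carbon. Both arrive on acyclic carbons, where hindrance in the phenol matters little, and the two ring B hydroxyls come from the acyl carbons.
- Weak points: A2 already contains the C–D ether, whose oxygen sits on the flanked carbon of ring C, so that linkage must come from another method. Each application needs separate syntheses of A1 and A2, the condensation, ester hydrolysis and a double decarboxylation, and A3 must be re-methylated before any further use.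
- Mechanistic risk: A2 can lose HCl and then acylate at oxygen as readily as at carbon, which would close an oxygen heterocycle instead of the benzene ring.
- Comparison: this road avoids the attack of a hindered phenoxide on an arene altogether, which the chosen plan cannot claim. Against that, the chosen plan makes all three linkages with one reaction and is much shorter.

**Alternative 2:** The cut is at the C4–O bond of ring C, with polarity reversed. Quinone diazide A4 (4-diazo-3,5-dimethoxycyclohexa-2,5-dien-1-one) would be converted by Rh2(OAc)4 (divalent rhodium) into a carbenoid that inserts into the O–H bond of 3,4,5-trimethoxyphenol A5. Tautomerisation would give the C–D phenol A6.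

- Merits: the crowded carbon is the electrophile and the nucleophile is an unhindered phenol. The product is already a free phenol, so the same diazide A4 could be added three times from ring D to ring A with no protecting-group steps. Ring A would even emerge with its para hydroxyl free.
- Step economy: this road is clearly better, three couplings and one demethylation against six coupling and deprotection steps plus a five-step building block.
- Weak points: rhodium carbenoids from quinone diazides are best known to arylate electron-rich arenes at carbon, and A5 and every later phenol offer two activated ortho C–H positions. The diazo carbon of A4 is flanked by two methoxy groups. A4 needs its own synthesis by diazotisation and is a potentially unstable diazo compound.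
- Comparison: the chosen plan sets against the better step count a bond-forming reaction whose chemoselectivity for oxygen is structurally enforced, because the ortho and para carbons of its nucleophile are blocked, and whose regiochemistry has a known controlling element.

**Alternative 3:** Ring D would be built last by a Dötz benzannulation. The aryloxy[(E)-2-ethoxyvinyl]carbene complex A7 of Cr(CO)5 (zerovalent chromium), carrying the trimer derived from phenol 18, would react with ethoxyacetylene A8. Alkyne insertion, CO insertion and six-electron closure would form the C1–C2, C3–C4 and C4–C5 bonds of ring D and give A9, with ring D as a 2,6-diethoxyphenol.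

- Merits: ring D arrives with its flanked hydroxyl free, and its ether bond is made by substitution at a carbene carbon instead of at an arene.
- Weak points: it addresses one of the three linkages and needs phenol 18, hence two hindered ether bonds, from another method. A7 would have to be assembled by attaching the doubly flanked oxygen of 18 to the carbene carbon, a substitution that crowding disfavours, and aryloxycarbene complexes of this kind are labile. The beta-ethoxyvinyl group of A7 is a Michael acceptor for that phenol. Ynol ethers such as A8 are poor and regiochemically unreliable partners. Chromium is stoichiometric.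
- Comparison: it would replace two simple steps of the chosen route (11 and 12) by a longer and less certain sequence. Its one advantage, a free hydroxyl without a benzyl group, is small because hydrogenolysis is the most reliable step in the plan.

Key step: step 7

## Route

Remark on the chemistry: the proton that ends up on C2 of each new ring is taken to come from the phenol O–H, directly or through acetonitrile, so the arylations are written without an added proton source.

Remark on the chemistry: benzyne 14 is a transient that CsF releases afresh from triflate 13 in each of the three arylations; it is entered as an intermediate at step 7, where it first forms, and steps 9 and 11 pass through it in the same way.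

Step 1
Reactants: 1 2,4,6-trimethoxybenzaldehyde
Product: 3 2,4,6-trimethoxyphenol, via 2,4,6-trimethoxyphenyl formate 2 (not isolated)
Conditions: H2O2 (30% aq.), H2SO4 (cat.), MeOH, rt
Reagents that add atoms: hydrogen peroxide, OO
Why: Dakin-type (Baeyer–Villiger) oxidation; the aryl group, with two ortho and one para methoxy donor, migrates to oxygen, and formate 2 is methanolysed in the same acidic medium, which keeps the air-sensitive phenol out of base.

Step 2
Reactants: 4 syringaldehyde; 5 benzyl bromide
Product: 6 4-(benzyloxy)-3,5-dimethoxybenzaldehyde
Conditions: K2CO3, DMF, 60 °C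
Reagents that add atoms: none
Why: Williamson ether synthesis on the only hydroxyl, whose acidity is raised by the para formyl group; the benzyl group marks the oxygen that will later be the flanked nucleophile.

Step 3
Reactants: 6 4-(benzyloxy)-3,5-dimethoxybenzaldehyde
Product: 8 4-(benzyloxy)-3,5-dimethoxyphenol, via 4-(benzyloxy)-3,5-dimethoxyphenyl formate 7 (not isolated)
Conditions: mCPBA, CH2Cl2, 0 °C to rt; aq. NaHCO3 wash; then K2CO3 (cat.), MeOH, rt
Reagents that add atoms: meta-chloroperoxybenzoic acid, OOC(=O)c1cccc(Cl)c1
Why: Dakin oxidation by way of a Baeyer–Villiger aryl migration, favoured by the para alkoxy group, followed by methanolysis of formate 7; the benzyl ether is inert to both stages.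

Step 4
Reactants: 8 4-(benzyloxy)-3,5-dimethoxyphenol
Product: 9 4-(benzyloxy)-2-bromo-3,5-dimethoxyphenol
Conditions: NBS (1.0 equiv), CH2Cl2, −78 to 0 °C
Reagents that add atoms: N-bromosuccinimide, O=C1CCC(=O)N1Br
Why: Electrophilic aromatic bromination; the phenol is C2-symmetric and its only free positions are the two equivalent carbons between the hydroxyl and a methoxy group, so regiochemistry is not in question and one equivalent at low temperature limits the reaction to one bromine.

Step 5
Reactants: 9 4-(benzyloxy)-2-bromo-3,5-dimethoxyphenol
Product: 10 [4-(benzyloxy)-2-bromo-3,5-dimethoxyphenoxy]trimethylsilane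
Conditions: HMDS, THF, reflux; volatiles removed in vacuo, used crude
Reagents that add atoms: hexamethyldisilazane, C[Si](C)(C)N[Si](C)(C)C
Why: O-silylation of a phenol with a silazane, driven by loss of ammonia; it leaves no salt and no acid, so the moisture-sensitive aryl silyl ether can be taken on after evaporation.

Step 6
Reactants: 10 [4-(benzyloxy)-2-bromo-3,5-dimethoxyphenoxy]trimethylsilane
Product: 13 4-(benzyloxy)-3,5-dimethoxy-2-(trimethylsilyl)phenyl trifluoromethanesulfonate, via aryllithium 11 (not isolated), via lithium 2-silylphenoxide 12 (not isolated)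
Conditions: n-BuLi, THF, −100 to −78 °C; then Tf2O, −100 to −78 °C
Reagents that add atoms: trifluoromethanesulfonic anhydride, O=S(=O)(OS(=O)(=O)C(F)(F)F)C(F)(F)F
Why: Bromine–lithium exchange gives 11, whose carbanion takes silicon from the neighbouring oxygen (retro-Brook 1,3-shift) to give phenoxide 12, which is triflated in the flask; exchange at these temperatures is much faster than deprotonation at the benzylic CH2 or on the ring.

Step 7
Reactants: 3 2,4,6-trimethoxyphenol; 13 4-(benzyloxy)-3,5-dimethoxy-2-(trimethylsilyl)phenyl trifluoromethanesulfonate
Product: 15 2-[4-(benzyloxy)-3,5-dimethoxyphenoxy]-1,3,5-trimethoxybenzene (A–B dimer), via 4-(benzyloxy)-3,5-dimethoxybenzyne 14 (not isolated)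
Conditions: CsF (3 equiv), MeCN, rt; 13 (1.5 equiv) added slowly to 3 and CsF
Reagents that add atoms: none
Why: Fluoride attacks silicon of 13 and loss of triflate from the resulting aryl anion gives benzyne 14, with its triple bond between C1 and C2 of the future ring B. The caesium phenoxide of 3 adds to C1 and the aryl anion left at C2 is protonated by another molecule of 3 or by acetonitrile, which forms the O–C1 and C2–H bonds. The closest known reaction type is the fluoride-induced O-arylation of phenols, ortho,ortho'-disubstituted ones included, by arynes released from ortho-silylaryl triflates. No ring is closed and no stereocentre is created. The selectivity needed is the sense of addition to the unsymmetrical aryne: the methoxy group on C3 withdraws inductively in the plane of the strained bond and distorts it so that C1 is the more linear, more electrophilic end, and the negative charge develops at C2 next to the oxygen-bearing carbon. Attack at C1 is also the less hindered path, since C2 lies beside that methoxy group. Because C2, C4 and C6 of the phenoxide all carry methoxy groups, arylation at carbon cannot give a stable arene and oxygen is the only productive nucleophilic site. No metal has to bind the crowded oxygen, which is why the double ortho substitution is tolerated.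

Step 8
Reactants: 15 2-[4-(benzyloxy)-3,5-dimethoxyphenoxy]-1,3,5-trimethoxybenzene
Product: 16 2,6-dimethoxy-4-(2,4,6-trimethoxyphenoxy)phenol
Conditions: H2 (1 atm), Pd/C, EtOAc–MeOH, rt
Reagents that add atoms: none
Why: Hydrogenolysis of the benzylic C–O bond; methyl ethers and the diaryl ether are untouched, and the hydroxyl freed is the flanked one on C4 of ring B.

Step 9
Reactants: 16 2,6-dimethoxy-4-(2,4,6-trimethoxyphenoxy)phenol; 13 4-(benzyloxy)-3,5-dimethoxy-2-(trimethylsilyl)phenyl trifluoromethanesulfonate
Product: 17 2-{4-[4-(benzyloxy)-3,5-dimethoxyphenoxy]-3,5-dimethoxyphenoxy}-1,3,5-trimethoxybenzene (A–B–C trimer)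
Conditions: CsF (3 equiv), MeCN, rt; 13 (1.5 equiv) added slowly
Reagents that add atoms: none
Why: Same fluoride-induced aryne O-arylation as step 7, with benzyne 14 released again from 13 in the flask; phenol 16 has the same 2,6-dimethoxy-4-oxy environment at its hydroxyl as 3, so oxygen attack at C1 of the aryne, directed by the C3 methoxy group, forms the O–C1 bond of ring C.

Step 10
Reactants: 17 2-{4-[4-(benzyloxy)-3,5-dimethoxyphenoxy]-3,5-dimethoxyphenoxy}-1,3,5-trimethoxybenzene
Product: 18 4-[2,6-dimethoxy-4-(2,4,6-trimethoxyphenoxy)phenoxy]-2,6-dimethoxyphenol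
Conditions: H2 (1 atm), Pd/C, EtOAc–MeOH, rt
Reagents that add atoms: none
Why: Hydrogenolysis of the single benzyl ether, as in step 8, frees the flanked hydroxyl on C4 of ring C.

Step 11
Reactants: 18 4-[2,6-dimethoxy-4-(2,4,6-trimethoxyphenoxy)phenoxy]-2,6-dimethoxyphenol; 13 4-(benzyloxy)-3,5-dimethoxy-2-(trimethylsilyl)phenyl trifluoromethanesulfonate
Product: 19 2-(4-{4-[4-(benzyloxy)-3,5-dimethoxyphenoxy]-3,5-dimethoxyphenoxy}-3,5-dimethoxyphenoxy)-1,3,5-trimethoxybenzene (A–B–C–D tetramer)
Conditions: CsF (3 equiv), MeCN (THF as co-solvent if needed), rt; 13 (1.5–2 equiv) added slowly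
Reagents that add atoms: none
Why: Third use of the aryne O-arylation, again through benzyne 14 generated from 13 by CsF; it forms the O–C1 bond of ring D with the same regiocontrol, and the benzyloxy group of the aryne becomes the future C4 hydroxyl of ring D.

Step 12
Reactants: 19 2-(4-{4-[4-(benzyloxy)-3,5-dimethoxyphenoxy]-3,5-dimethoxyphenoxy}-3,5-dimethoxyphenoxy)-1,3,5-trimethoxybenzene
Product: 20 4-{4-[2,6-dimethoxy-4-(2,4,6-trimethoxyphenoxy)phenoxy]-2,6-dimethoxyphenoxy}-2,6-dimethoxyphenol
Conditions: H2 (1 atm), Pd/C, EtOAc–MeOH, rt
Reagents that add atoms: none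
Why: Hydrogenolysis removes the last benzyl group as toluene before any Lewis acid is used, so that no benzyl cation can alkylate the electron-rich rings in the final step.

Step 13
Reactants: 20 4-{4-[2,6-dimethoxy-4-(2,4,6-trimethoxyphenoxy)phenoxy]-2,6-dimethoxyphenoxy}-2,6-dimethoxyphenol
Product: 21 2-{4-[4-(3,4,5-trihydroxyphenoxy)-3,5-dihydroxyphenoxy]-3,5-dihydroxyphenoxy}benzene-1,3,5-triol (target)
Conditions: BBr3 (about 3 equiv per OMe), CH2Cl2, −78 °C to rt; MeOH then H2O at 0 °C, under argon
Reagents that add atoms: none
Why: Lewis-acid demethylation of aryl methyl ethers; boron binds each methoxy oxygen and bromide attacks the methyl carbon by SN2, a path closed to the diaryl ether bonds, whose carbons are both sp2; the boron–oxygen bonds are hydrolysed on quench.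

## Compound list

The target and all intermediates are achiral, so no SMILES carries stereodescriptors.

1 | 2,4,6-trimethoxybenzaldehyde | COc1cc(OC)c(C=O)c(OC)c1 | starting material
2 | 2,4,6-trimethoxyphenyl formate | COc1cc(OC)c(OC=O)c(OC)c1 | intermediate (not isolated)
3 | 2,4,6-trimethoxyphenol | COc1cc(OC)c(O)c(OC)c1 | intermediate
4 | syringaldehyde (4-hydroxy-3,5-dimethoxybenzaldehyde) | COc1cc(C=O)cc(OC)c1O | starting material
5 | benzyl bromide | BrCc1ccccc1 | starting material
6 | 4-(benzyloxy)-3,5-dimethoxybenzaldehyde | COc1cc(C=O)cc(OC)c1OCc1ccccc1 | intermediate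
7 | 4-(benzyloxy)-3,5-dimethoxyphenyl formate | COc1cc(OC=O)cc(OC)c1OCc1ccccc1 | intermediate (not isolated)
8 | 4-(benzyloxy)-3,5-dimethoxyphenol | COc1cc(O)cc(OC)c1OCc1ccccc1 | intermediate
9 | 4-(benzyloxy)-2-bromo-3,5-dimethoxyphenol | COc1cc(O)c(Br)c(OC)c1OCc1ccccc1 | intermediate
10 | [4-(benzyloxy)-2-bromo-3,5-dimethoxyphenoxy]trimethylsilane | COc1cc(O[Si](C)(C)C)c(Br)c(OC)c1OCc1ccccc1 | intermediate
11 | {3-(benzyloxy)-2,4-dimethoxy-6-[(trimethylsilyl)oxy]phenyl}lithium | COc1cc(O[Si](C)(C)C)c([Li])c(OC)c1OCc1ccccc1 | intermediate (not isolated)
12 | lithium 4-(benzyloxy)-3,5-dimethoxy-2-(trimethylsilyl)phenoxide | [Li+].[O-]c1cc(OC)c(OCc2ccccc2)c(OC)c1[Si](C)(C)C | intermediate (not isolated)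
13 | 4-(benzyloxy)-3,5-dimethoxy-2-(trimethylsilyl)phenyl trifluoromethanesulfonate | COc1cc(OS(=O)(=O)C(F)(F)F)c([Si](C)(C)C)c(OC)c1OCc1ccccc1 | intermediate
14 | 4-(benzyloxy)-3,5-dimethoxybenzyne | COC1=CC#CC(OC)=C1OCc1ccccc1 | intermediate (not isolated)
15 | 2-[4-(benzyloxy)-3,5-dimethoxyphenoxy]-1,3,5-trimethoxybenzene | COc1cc(OC)c(Oc2cc(OC)c(OCc3ccccc3)c(OC)c2)c(OC)c1 | intermediate
16 | 2,6-dimethoxy-4-(2,4,6-trimethoxyphenoxy)phenol | COc1cc(OC)c(Oc2cc(OC)c(O)c(OC)c2)c(OC)c1 | intermediate
17 | 2-{4-[4-(benzyloxy)-3,5-dimethoxyphenoxy]-3,5-dimethoxyphenoxy}-1,3,5-trimethoxybenzene | COc1cc(OC)c(Oc2cc(OC)c(Oc3cc(OC)c(OCc4ccccc4)c(OC)c3)c(OC)c2)c(OC)c1 | intermediate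
18 | 4-[2,6-dimethoxy-4-(2,4,6-trimethoxyphenoxy)phenoxy]-2,6-dimethoxyphenol | COc1cc(OC)c(Oc2cc(OC)c(Oc3cc(OC)c(O)c(OC)c3)c(OC)c2)c(OC)c1 | intermediate
19 | 2-(4-{4-[4-(benzyloxy)-3,5-dimethoxyphenoxy]-3,5-dimethoxyphenoxy}-3,5-dimethoxyphenoxy)-1,3,5-trimethoxybenzene | COc1cc(OC)c(Oc2cc(OC)c(Oc3cc(OC)c(Oc4cc(OC)c(OCc5ccccc5)c(OC)c4)c(OC)c3)c(OC)c2)c(OC)c1 | intermediate
20 | 4-{4-[2,6-dimethoxy-4-(2,4,6-trimethoxyphenoxy)phenoxy]-2,6-dimethoxyphenoxy}-2,6-dimethoxyphenol | COc1cc(OC)c(Oc2cc(OC)c(Oc3cc(OC)c(Oc4cc(OC)c(O)c(OC)c4)c(OC)c3)c(OC)c2)c(OC)c1 | intermediate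
21 | 2-{4-[4-(3,4,5-trihydroxyphenoxy)-3,5-dihydroxyphenoxy]-3,5-dihydroxyphenoxy}benzene-1,3,5-triol | Oc1cc(O)c(Oc2cc(O)c(Oc3cc(O)c(Oc4cc(O)c(O)c(O)c4)c(O)c3)c(O)c2)c(O)c1 | target

## Step count and risk

Total: 13 steps. Longest linear sequence: 12 steps, from syringaldehyde 4 through steps 2 to 13. Step 1 is the only branch. Triflate 13 is consumed in steps 7, 9 and 11 and must be made in corresponding quantity.

**Step 7 (key step; the same holds for steps 9 and 11).**
- What may go wrong: oxygen attack by the doubly flanked phenoxide may be slow compared with other fates of the aryne, namely capture by fluoride, self-reaction, or addition of the product's aryl anion to a second aryne.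
- The phenoxide may also attack the sulfur of 13 and take over the triflyl group before fluoride reaches silicon.
- The directing effect of the C3 methoxy group could be eroded by the oxygens on C4 and C5.
- Fallback: the same O–C1 bond is made by a copper-mediated Ullmann ether synthesis, setting out from phenol 3 and benzyl bromide 5. Commercial 4-bromo-2,6-dimethoxyphenol F1 is benzylated with 5 (K2CO3, DMF) to 2-(benzyloxy)-5-bromo-1,3-dimethoxybenzene F2. F2 is coupled with 3 (CuI, monovalent copper, picolinic acid, K3PO4, DMSO, about 100 °C), and the route is rejoined at 15. The position of the ether is then fixed by the bromine and not by the aryne. The same bromide would serve phenols 16 and 18 and rejoin at 17 and 19.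

**Step 13.**
- What may go wrong: cleavage may stall at the last flanked methoxy groups once boron-bound polyphenolate aggregates separate from dichloromethane.
- The decaphenol may be lost by air oxidation and by irreversible adsorption during isolation.
- Fallback: a derivatise, purify and release sequence from 20. After the BBr3 treatment the crude material is acetylated at once (Ac2O, pyridine) to the decaacetate F3 of polyphenol 21. F3 is air-stable, can be chromatographed on silica and can be separated from partly methylated material, which can be returned to the demethylation. Acid-catalysed methanolysis (HCl from acetyl chloride in degassed MeOH, rt) then gives 21.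

**Step 6.**
- What may go wrong: the O–Si bond of crude 10 may be cleaved, by adventitious water or by butyllithium at silicon, before exchange, so that no silyl group reaches carbon and the triflation falls on a phenoxide that lacks silicon.
- Butyllithium may deprotonate the benzylic CH2.
- Fallback: directed ortho-metalation replaces bromination and silyl migration, setting out from phenol 8 and returning at 13, which also bypasses steps 4 and 5.
  - Phenol 8 and isopropyl isocyanate (Et3N, CH2Cl2) give 4-(benzyloxy)-3,5-dimethoxyphenyl isopropylcarbamate F4.
  - F4 is N-silylated in the flask (TBSOTf, TMEDA, Et2O) to 4-(benzyloxy)-3,5-dimethoxyphenyl N-(tert-butyldimethylsilyl)-N-isopropylcarbamate F5.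
  - F5 is lithiated (n-BuLi, TMEDA, −78 °C) at the carbon between the carbamate and a methoxy group and quenched with TMSCl. Dilute acid work-up takes the silyl group off nitrogen and gives 4-(benzyloxy)-3,5-dimethoxy-2-(trimethylsilyl)phenyl isopropylcarbamate F6.
  - DBU and Et2NH in MeCN release 4-(benzyloxy)-3,5-dimethoxy-2-(trimethylsilyl)phenol F7, which is triflated in the same flask with PhNTf2 to give 13.

**Step 4.**
- What may go wrong: a second bromination at the remaining ortho position, and oxidation of the very electron-rich para-alkoxyphenol to a quinone by the N-bromo reagent.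
- Fallback: bromination is moved in front of the Dakin step, where the formyl group tempers the ring, setting out from aldehyde 6 and returning at 9. Aldehyde 6 is brominated (NBS, MeCN, rt) to 4-(benzyloxy)-2-bromo-3,5-dimethoxybenzaldehyde F8. Baeyer–Villiger oxidation (mCPBA, CH2Cl2) gives 4-(benzyloxy)-2-bromo-3,5-dimethoxyphenyl formate F9, and methanolysis (K2CO3 cat., MeOH) gives 9.

## Further compounds

F1 | step 7 | 4-bromo-2,6-dimethoxyphenol | COc1cc(Br)cc(OC)c1O
F2 | step 7 | 2-(benzyloxy)-5-bromo-1,3-dimethoxybenzene | COc1cc(Br)cc(OC)c1OCc1ccccc1
F3 | step 13 | decaacetate of 21 | CC(=O)Oc1cc(OC(C)=O)c(Oc2cc(OC(C)=O)c(Oc3cc(OC(C)=O)c(Oc4cc(OC(C)=O)c(OC(C)=O)c(OC(C)=O)c4)c(OC(C)=O)c3)c(OC(C)=O)c2)c(OC(C)=O)c1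
F4 | step 6 | 4-(benzyloxy)-3,5-dimethoxyphenyl isopropylcarbamate | COc1cc(OC(=O)NC(C)C)cc(OC)c1OCc1ccccc1
F5 | step 6 | 4-(benzyloxy)-3,5-dimethoxyphenyl N-(tert-butyldimethylsilyl)-N-isopropylcarbamate | COc1cc(OC(=O)N(C(C)C)[Si](C)(C)C(C)(C)C)cc(OC)c1OCc1ccccc1
F6 | step 6 | 4-(benzyloxy)-3,5-dimethoxy-2-(trimethylsilyl)phenyl isopropylcarbamate | COc1cc(OC(=O)NC(C)C)c([Si](C)(C)C)c(OC)c1OCc1ccccc1
F7 | step 6 | 4-(benzyloxy)-3,5-dimethoxy-2-(trimethylsilyl)phenol | COc1cc(O)c([Si](C)(C)C)c(OC)c1OCc1ccccc1
F8 | step 4 | 4-(benzyloxy)-2-bromo-3,5-dimethoxybenzaldehyde | COc1cc(C=O)c(Br)c(OC)c1OCc1ccccc1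
F9 | step 4 | 4-(benzyloxy)-2-bromo-3,5-dimethoxyphenyl formate | COc1cc(OC=O)c(Br)c(OC)c1OCc1ccccc1
A1 | alternative 1 | dimethyl 3-(2,4,6-trimethoxyphenoxy)pent-2-enedioate | COC(=O)C=C(CC(=O)OC)Oc1c(OC)cc(OC)cc1OC
A2 | alternative 1 | 2-[3,5-dimethoxy-4-(3,4,5-trimethoxyphenoxy)phenoxy]propanedioyl dichloride | O=C(Cl)C(Oc1cc(OC)c(Oc2cc(OC)c(OC)c(OC)c2)c(OC)c1)C(=O)Cl
A3 | alternative 1 | dimethyl 5-[3,5-dimethoxy-4-(3,4,5-trimethoxyphenoxy)phenoxy]-4,6-dihydroxy-2-(2,4,6-trimethoxyphenoxy)benzene-1,3-dicarboxylate | COC(=O)c1c(O)c(Oc2cc(OC)c(Oc3cc(OC)c(OC)c(OC)c3)c(OC)c2)c(O)c(C(=O)OC)c1Oc1c(OC)cc(OC)cc1OC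
A4 | alternative 2 | 4-diazo-3,5-dimethoxycyclohexa-2,5-dien-1-one | COC1=CC(=O)C=C(OC)C1=[N+]=[N-]
A5 | alternative 2 | 3,4,5-trimethoxyphenol | COc1cc(O)cc(OC)c1OC
A6 | alternative 2 | 3,5-dimethoxy-4-(3,4,5-trimethoxyphenoxy)phenol | COc1cc(O)cc(OC)c1Oc1cc(OC)c(OC)c(OC)c1
A7 | alternative 3 | pentacarbonyl{[(E)-2-ethoxyvinyl][4-(2,6-dimethoxy-4-(2,4,6-trimethoxyphenoxy)phenoxy)-2,6-dimethoxyphenoxy]carbene}chromium | CCO/C=C/C(Oc1c(OC)cc(Oc2c(OC)cc(Oc3c(OC)cc(OC)cc3OC)cc2OC)cc1OC)=[Cr](=C=O)(=C=O)(=C=O)(=C=O)=C=O
A8 | alternative 3 | ethoxyacetylene | CCOC#C
A9 | alternative 3 | 4-{4-[2,6-dimethoxy-4-(2,4,6-trimethoxyphenoxy)phenoxy]-2,6-dimethoxyphenoxy}-2,6-diethoxyphenol | CCOc1cc(Oc2c(OC)cc(Oc3c(OC)cc(Oc4c(OC)cc(OC)cc4OC)cc3OC)cc2OC)cc(OCC)c1O
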